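**Retrosynthetic overview**
1. The C8 ketone, the C7 methine carrying CH3 and the C6 carbinol (a β-hydroxy ketone with anti CH3/OH) are the retron of a 4,5-dihydroisoxazole ring (C8, C7, C6, O, N); that ring is opened only in the last step (N–O cleavage, imine hydrolysis).
2. Key disconnection C8–C7 (with O–C6): magnesium-alkoxide-directed nitrile oxide cycloaddition of the C8–C24 nitrile oxide to (2S,3E)-2-methylpent-3-en-1-ol; the C4 hydroxyl, two atoms from C6, steers regio- and facial selectivity and then serves as handle.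
3. C3–C4: Negishi coupling of the C4 iodide with the (E)-enol triflate of an acetoacetate (C1–C3).
4. Northern half: C17–C18 Stille, C16=C17 Stork–Zhao olefination, C11–C12 Suzuki; C9 by Evans hydroxymethylation, C15 by Evans alkylation, C20/C21 by Brown crotylboration.
5. Ring order: dihydropyranone first (ring-closing metathesis, step 4), temporary isoxazoline second (step 25), isoxazoline opened last (step 29).

Key step: step 25

Numbering: C1 is the carboxylic acid carbon, C8 the ketone carbon, C9 the CH2OH-bearing carbon, C17 the ethyl-bearing alkene carbon, C20–C24 the lactone carbons (C20 = O–CH, C24 = C=O).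
Assumption: compounds 1, 6, 10, 14, 26 and 31 are bought; the southern half enters the key step as its stereodefined C4–C7 core (alcohol 30), because only the free C4 hydroxyl can direct the cycloaddition, and C1–C3 are clipped onto C4 directly afterwards.

**Dihydropyranone stannane (C18–C24)**

Step 1
Reactants: 1 (E)-3-(tributylstannyl)prop-2-en-1-ol
Product: 2 (E)-3-(tributylstannyl)prop-2-enal
Conditions: MnO2 (activated, excess), CH2Cl2, 23 °C
Reagents that add atoms: none
Why: Allylic alcohol oxidation on MnO2 is neutral and should leave the vinyl–tin bond and the E geometry untouched.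

Step 2
Reactants: 2 (E)-3-(tributylstannyl)prop-2-enal
Product: 3 (1E,3S,4S)-4-methyl-1-(tributylstannyl)hexa-1,5-dien-3-ol
Conditions: trans-2-butene, n-BuLi, KOt-Bu, THF, −78 to −45 °C; (−)-Ipc2BOMe; BF3·OEt2; then 2, −78 °C; HOCH2CH2NH2 work-up
Reagents that add atoms: (E)-crotyldiisopinocampheylborane C/C=C/CB([C@@H]1C[C@@H]2C[C@H]([C@H]1C)C2(C)C)[C@@H]1C[C@@H]2C[C@H]([C@H]1C)C2(C)C, made in the flask from trans-2-butene C/C=C/C
Why: Brown crotylboration through a closed chair transition state should turn the E-crotyl geometry into the anti C20–O/C21–CH3 relation, while the isopinocampheyl groups derived from (+)-α-pinene direct attack to the si face of the aldehyde and so set both centres.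

Step 3
Reactants: 3 (1E,3S,4S)-4-methyl-1-(tributylstannyl)hexa-1,5-dien-3-ol
Product: 4 (1E,3S,4S)-4-methyl-1-(tributylstannyl)hexa-1,5-dien-3-yl prop-2-enoate
Conditions: acryloyl chloride, i-Pr2NEt, DMAP (cat.), CH2Cl2, −20 to 0 °C
Reagents that add atoms: acryloyl chloride C=CC(=O)Cl
Why: Plain O-acylation of a secondary alcohol, with no stereocentre involved.

Step 4
Reactants: 4 (1E,3S,4S)-4-methyl-1-(tributylstannyl)hexa-1,5-dien-3-yl prop-2-enoate
Product: 5 (5S,6S)-5-methyl-6-[(E)-2-(tributylstannyl)ethenyl]-5,6-dihydro-2H-pyran-2-one (5,6-trans)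
Conditions: second-generation Grubbs catalyst (5 mol %), CH2Cl2 (5 mM), 40 °C
Reagents that add atoms: none
Why: Ring-closing metathesis should engage the terminal vinyl group and the acrylate to close the six-membered lactone, the bulky stannyl alkene staying out of the reaction, and the anti adduct gives the trans ring.

**C12–C16 boronate**

Step 5
Reactants: 6 (S)-4-benzyl-3-propanoyl-1,3-oxazolidin-2-one
Product: 7 (S)-4-benzyl-3-[(R)-2-methylpent-4-ynoyl]-1,3-oxazolidin-2-one
Conditions: NaN(SiMe3)2, THF, −78 °C; propargyl bromide, −78 to −40 °C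
Reagents that add atoms: propargyl bromide C#CCBr
Why: Evans alkylation: the chelated Z-enolate is alkylated on the face away from the benzyl group, which sets C15.

Step 6
Reactants: 7 (S)-4-benzyl-3-[(R)-2-methylpent-4-ynoyl]-1,3-oxazolidin-2-one
Product: 8 (R)-2-methylpent-4-yn-1-ol
Conditions: LiBH4, MeOH (1 equiv), Et2O, 0 °C
Reagents that add atoms: none
Why: Reductive removal of the Evans auxiliary with borohydride gives the primary alcohol without touching the stereocentre.

Step 7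
Reactants: 8 (R)-2-methylpent-4-yn-1-ol
Product: 9 (2R,4E)-2-methyl-5-(4,4,5,5-tetramethyl-1,3,2-dioxaborolan-2-yl)pent-4-en-1-ol
Conditions: pinacolborane (2.2 equiv), Cp2Zr(H)Cl (10 mol %), Et3N (10 mol %), CH2Cl2, 25 °C; aq. NH4Cl
Reagents that add atoms: pinacolborane [H]B1OC(C)(C)C(C)(C)O1
Why: Zirconium-catalysed syn hydroboration of the terminal alkyne should give the E-alkenylboronate; the transient O–B bond is hydrolysed on work-up.

**C8–C11 vinyl iodide**

Step 8
Reactants: 10 pent-3-yn-1-ol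
Product: 12 (E)-4-iodopent-3-en-1-ol, via alkenylzirconocene 11 (not isolated)
Conditions: Cp2Zr(H)Cl (2.5 equiv), THF, 40 °C; then I2, 0 °C
Reagents that add atoms: iodine II
Why: Hydrozirconation (syn addition, equilibrated with excess hydride to place zirconium on the methyl-bearing carbon) followed by iodinolysis with retention should give the E-iodoalkene.

Step 9
Reactants: 12 (E)-4-iodopent-3-en-1-ol
Product: 13 (E)-4-iodopent-3-enoic acid
Conditions: TEMPO (20 mol %), PhI(OAc)2 (2.2 equiv), MeCN/H2O, 23 °C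
Reagents that add atoms: water O
Why: Oxoammonium-mediated oxidation of the primary alcohol through the aldehyde hydrate gives the acid under near-neutral conditions that should not move the double bond.

Step 10
Reactants: 13 (E)-4-iodopent-3-enoic acid; 14 (R)-4-benzyl-1,3-oxazolidin-2-one
Product: 16 (R)-4-benzyl-3-[(E)-4-iodopent-3-enoyl]-1,3-oxazolidin-2-one, via mixed pivalic anhydride 15 (not isolated)
Conditions: t-BuCOCl, Et3N, THF, −20 °C; then 14, LiCl, −20 to 23 °C
Reagents that add atoms: none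
Why: N-acylation of the oxazolidinone through the mixed anhydride avoids strong base, so the β,γ-double bond should not move into conjugation.

Step 11
Reactants: 16 (R)-4-benzyl-3-[(E)-4-iodopent-3-enoyl]-1,3-oxazolidin-2-one
Product: 17 (R)-4-benzyl-3-[(2S,3E)-2-(hydroxymethyl)-4-iodopent-3-enoyl]-1,3-oxazolidin-2-one
Conditions: TiCl4, i-Pr2NEt, CH2Cl2, 0 °C; 1,3,5-trioxane, TiCl4, 0 °C
Reagents that add atoms: 1,3,5-trioxane C1OCOCO1
Why: Evans titanium-enolate hydroxymethylation: formaldehyde released from trioxane adds to the α-carbon of the chelated Z-enolate anti to the benzyl group, which sets C9, and α-deprotonation leaves the C10=C11 geometry as it is.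

Step 12
Reactants: 17 (R)-4-benzyl-3-[(2S,3E)-2-(hydroxymethyl)-4-iodopent-3-enoyl]-1,3-oxazolidin-2-one
Product: 18 (2S,3E)-2-(hydroxymethyl)-4-iodo-N-methoxy-N-methylpent-3-enamide
Conditions: MeNH(OMe)·HCl, AlMe3, THF, −15 to 0 °C
Reagents that add atoms: N,O-dimethylhydroxylamine hydrochloride CNOC.Cl
Why: Weinreb transamination, helped by the free β-hydroxyl through an aluminium alkoxide, removes the auxiliary without enolization.

Step 13
Reactants: 18 (2S,3E)-2-(hydroxymethyl)-4-iodo-N-methoxy-N-methylpent-3-enamide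
Product: 19 (2S,3E)-2-{[(tert-butyldimethylsilyl)oxy]methyl}-4-iodo-N-methoxy-N-methylpent-3-enamide
Conditions: TBSCl, imidazole, DMF, 23 °C
Reagents that add atoms: tert-butyldimethylsilyl chloride CC(C)(C)[Si](C)(C)Cl
Why: Standard silylation of the primary alcohol, which must stay masked until step 28.

**Assembly of the northern aldoxime**

Step 14
Reactants: 9 (2R,4E)-2-methyl-5-(4,4,5,5-tetramethyl-1,3,2-dioxaborolan-2-yl)pent-4-en-1-ol; 19 (2S,3E)-2-{[(tert-butyldimethylsilyl)oxy]methyl}-4-iodo-N-methoxy-N-methylpent-3-enamide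
Product: 20 (2S,3E,5E,8R)-2-{[(tert-butyldimethylsilyl)oxy]methyl}-9-hydroxy-N-methoxy-N,4,8-trimethylnona-3,5-dienamide
Conditions: Pd(PPh3)4 (5 mol %), TlOEt, THF/H2O (3:1), 23 °C
Reagents that add atoms: none
Why: Suzuki–Miyaura coupling of alkenyl partners proceeds with retention on both sides and should give the E,E-diene (C11–C12 bond) within minutes at room temperature.

Step 15
Reactants: 20 (2S,3E,5E,8R)-2-{[(tert-butyldimethylsilyl)oxy]methyl}-9-hydroxy-N-methoxy-N,4,8-trimethylnona-3,5-dienamide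
Product: 21 (2S,3E,5E,8R)-2-{[(tert-butyldimethylsilyl)oxy]methyl}-N-methoxy-N,4,8-trimethyl-9-oxonona-3,5-dienamide
Conditions: Dess–Martin periodinane, NaHCO3, CH2Cl2, 0 °C
Reagents that add atoms: none
Why: Buffered Dess–Martin oxidation gives the α-methyl aldehyde without epimerization.

Step 16
Reactants: 21 (2S,3E,5E,8R)-2-{[(tert-butyldimethylsilyl)oxy]methyl}-N-methoxy-N,4,8-trimethyl-9-oxonona-3,5-dienamide
Product: 22 (2S,3E,5E,8R,9Z)-2-{[(tert-butyldimethylsilyl)oxy]methyl}-10-iodo-N-methoxy-N,4,8-trimethyldodeca-3,5,9-trienamide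
Conditions: [Ph3PCH2CH2CH3]Br, n-BuLi, THF, 23 °C; I2, −78 °C; NaN(SiMe3)2, −20 °C; then 21, −78 to −20 °C
Reagents that add atoms: (1-iodopropylidene)triphenylphosphorane CCC(I)=P(c1ccccc1)(c1ccccc1)c1ccccc1, made in the flask from propyltriphenylphosphonium bromide CCC[P+](c1ccccc1)(c1ccccc1)c1ccccc1.[Br-] and iodine II
Why: Stork–Zhao olefination with an α-iodo ylide should place the aldehyde residue cis to iodine under kinetic control, which is the Z geometry needed at C16=C17.

Step 17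
Reactants: 22 (2S,3E,5E,8R,9Z)-2-{[(tert-butyldimethylsilyl)oxy]methyl}-10-iodo-N-methoxy-N,4,8-trimethyldodeca-3,5,9-trienamide
Product: 24 (2R,3E,5E,8R,9Z)-2-{[(tert-butyldimethylsilyl)oxy]methyl}-10-iodo-4,8-dimethyldodeca-3,5,9-trienal oxime, via aldehyde 23 (not isolated)
Conditions: i-Bu2AlH, THF, −78 °C; aq. potassium sodium tartrate; then NH2OH·HCl, pyridine, EtOH, 0 °C
Reagents that add atoms: hydroxylamine hydrochloride NO.Cl
Why: Weinreb amide reduction stops at the aldehyde through the stable chelate, and immediate oxime condensation stores the epimerizable β,γ-unsaturated aldehyde in a configurationally safe form (the change of the C9 descriptor is only a change of priorities).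

Step 18
Reactants: 24 (2R,3E,5E,8R,9Z)-2-{[(tert-butyldimethylsilyl)oxy]methyl}-10-iodo-4,8-dimethyldodeca-3,5,9-trienal oxime; 5 (5S,6S)-5-methyl-6-[(E)-2-(tributylstannyl)ethenyl]-5,6-dihydro-2H-pyran-2-one
Product: 25 (2R,3E,5E,8R,9Z,11E)-2-{[(tert-butyldimethylsilyl)oxy]methyl}-10-ethyl-4,8-dimethyl-12-[(2R,3S)-3-methyl-6-oxo-3,6-dihydro-2H-pyran-2-yl]dodeca-3,5,9,11-tetraenal oxime
Conditions: Pd2(dba)3 (5 mol %), AsPh3, NMP, 23 to 40 °C
Reagents that add atoms: none
Why: Stille coupling is base-free and stereoretentive, so the Z,E-diene (C17–C18 bond) should form without harm to the lactone or the oxime.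

**Southern alkenol (C4–C7)**

Step 19
Reactants: 26 methyl (R)-3-hydroxy-2-methylpropanoate
Product: 27 methyl (R)-3-[(tert-butyldimethylsilyl)oxy]-2-methylpropanoate
Conditions: TBSCl, imidazole, CH2Cl2, 23 °C
Reagents that add atoms: tert-butyldimethylsilyl chloride CC(C)(C)[Si](C)(C)Cl
Why: Silylation of the chiral-pool hydroxy ester; its stereocentre becomes C5.

Step 20
Reactants: 27 methyl (R)-3-[(tert-butyldimethylsilyl)oxy]-2-methylpropanoate
Product: 28 (R)-3-[(tert-butyldimethylsilyl)oxy]-2-methylpropanal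
Conditions: i-Bu2AlH, CH2Cl2, −78 °C
Reagents that add atoms: none
Why: Partial ester reduction at low temperature stops at the aluminium hemiacetal and should give the aldehyde without epimerization.

Step 21
Reactants: 28 (R)-3-[(tert-butyldimethylsilyl)oxy]-2-methylpropanal
Product: 29 tert-butyldimethyl{[(2S,3E)-2-methylpent-3-en-1-yl]oxy}silane
Conditions: CrCl2, CH3CHI2, THF, 23 °C
Reagents that add atoms: 1,1-diiodoethane CC(I)I
Why: Takai–Utimoto ethylidenation with a geminal dichromium reagent is E-selective and non-basic, so the α-stereocentre should survive.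

Step 22
Reactants: 29 tert-butyldimethyl{[(2S,3E)-2-methylpent-3-en-1-yl]oxy}silane
Product: 30 (2S,3E)-2-methylpent-3-en-1-ol
Conditions: Bu4NF, THF, 23 °C
Reagents that add atoms: none
Why: Fluoride desilylation frees the hydroxyl that will direct the key step.

**C1–C3 enol triflate**

Step 23
Reactants: 31 2-(trimethylsilyl)ethanol
Product: 32 2-(trimethylsilyl)ethyl 3-oxobutanoate
Conditions: 2,2,6-trimethyl-4H-1,3-dioxin-4-one, xylene, 120 °C
Reagents that add atoms: 2,2,6-trimethyl-4H-1,3-dioxin-4-one CC1=CC(=O)OC(C)(C)O1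
Why: Thermal retro-[4+2] release of acetylketene and its capture by the alcohol is a standard acetoacetylation.

Step 24
Reactants: 32 2-(trimethylsilyl)ethyl 3-oxobutanoate
Product: 33 2-(trimethylsilyl)ethyl (E)-3-{[(trifluoromethyl)sulfonyl]oxy}but-2-enoate
Conditions: Tf2O, 25% aq. Me4NOH, hexane, 5 to 10 °C
Reagents that add atoms: trifluoromethanesulfonic anhydride O=S(=O)(OS(=O)(=O)C(F)(F)F)C(F)(F)F
Why: O-sulfonylation of the non-chelated ammonium enolate should give the E-enol triflate, whose geometry becomes that of C2=C3.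

**Union and endgame**

Step 25
Reactants: 25 (2R,3E,5E,8R,9Z,11E)-2-{[(tert-butyldimethylsilyl)oxy]methyl}-10-ethyl-4,8-dimethyl-12-[(2R,3S)-3-methyl-6-oxo-3,6-dihydro-2H-pyran-2-yl]dodeca-3,5,9,11-tetraenal oxime; 30 (2S,3E)-2-methylpent-3-en-1-ol
Product: 36 (4S,5S)-5-[(2R)-1-hydroxypropan-2-yl]-4-methyl-3-(C9–C24 chain of 25)-4,5-dihydro-1,2-oxazole, via hydroximoyl chloride 34 (not isolated), via nitrile oxide 35 (not isolated)
Conditions: t-BuOCl, CH2Cl2, −78 °C; then cannula into 30 (2 equiv), i-PrOH, EtMgBr, CH2Cl2, 0 to 23 °C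
Reagents that add atoms: none
Why: Chlorination of the aldoxime gives hydroximoyl chloride 34, which the magnesium alkoxides dehydrochlorinate to nitrile oxide 35; its oxygen binds the magnesium alkoxide of 30 and a concerted suprafacial [3+2] cycloaddition to C6=C7 follows, the closest known reaction type being the magnesium-alkoxide-directed nitrile oxide cycloaddition of allylic and homoallylic alcohols. The one ring closed is the 4,5-dihydroisoxazole (C8, C7, C6, O, N), formed by intermolecular 1,3-dipolar cycloaddition in which C8–C7 and O–C6 are made together. C7 and C6 are the new stereocentres: their anti (4,5-trans) relation follows from the E geometry of 30, and their absolute sense from C5, because in the six-membered magnesium chelate the CH2O–Mg arm lies on the attacked face, the C5 hydrogen eclipses the alkene and the C5 methyl points away. Regioselectivity (oxygen to C6, carbon to C7) comes from the same chelate, which puts the dipole oxygen on the alkene carbon nearer the alkoxide. Chemoselectivity over the six other C=C bonds of 35 and over dimerization rests on the rate acceleration that only the alkoxide-bearing alkene enjoys, on the excess of cheap 30 and on the α-branching of 35. The step should thus deliver the masked C8 carbonyl, the C6 oxygen and both stereocentres in one operation from a six-carbon chiral-pool alcohol.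

Step 26
Reactants: 36 (4S,5S)-5-[(2R)-1-hydroxypropan-2-yl]-4-methyl-3-(C9–C24 chain of 25)-4,5-dihydro-1,2-oxazole
Product: 37 (4S,5S)-5-[(2S)-1-iodopropan-2-yl]-4-methyl-3-(C9–C24 chain of 25)-4,5-dihydro-1,2-oxazole
Conditions: I2, PPh3, imidazole, CH2Cl2, 0 °C
Reagents that add atoms: iodine II
Why: Appel-type (Garegg–Samuelsson) iodination of the primary alcohol is neutral; the directing group becomes the coupling handle and no stereocentre is touched (descriptor changes are priority changes only).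

Step 27
Reactants: 37 (4S,5S)-5-[(2S)-1-iodopropan-2-yl]-4-methyl-3-(C9–C24 chain of 25)-4,5-dihydro-1,2-oxazole; 33 2-(trimethylsilyl)ethyl (E)-3-{[(trifluoromethyl)sulfonyl]oxy}but-2-enoate
Product: 39 2-(trimethylsilyl)ethyl (2E,5R)-3-methyl-5-[(4S,5R)-4-methyl-3-(C9–C24 chain of 25)-4,5-dihydro-1,2-oxazol-5-yl]hex-2-enoate, via alkylzinc iodide 38 (not isolated)
Conditions: Zn dust (activated with BrCH2CH2Br and Me3SiCl), LiCl, THF, 35 °C; then 33, Pd(PPh3)4 (5 mol %), THF/NMP, 40 °C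
Reagents that add atoms: none
Why: Negishi coupling of a primary alkylzinc with an enol triflate retains the alkene geometry and tolerates ester, lactone and isoxazoline, so the E-configured C2=C3 enoate should be attached at C4.

Step 28
Reactants: 39 2-(trimethylsilyl)ethyl (2E,5R)-3-methyl-5-[(4S,5R)-4-methyl-3-(C9–C24 chain of 25)-4,5-dihydro-1,2-oxazol-5-yl]hex-2-enoate
Product: 40 (2E,5R)-5-[(4S,5R)-3-{(2R,3E,5E,8R,9Z,11E)-10-ethyl-1-hydroxy-4,8-dimethyl-12-[(2R,3S)-3-methyl-6-oxo-3,6-dihydro-2H-pyran-2-yl]dodeca-3,5,9,11-tetraen-2-yl}-4-methyl-4,5-dihydro-1,2-oxazol-5-yl]-3-methylhex-2-enoic acid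
Conditions: TASF, DMF, 0 °C
Reagents that add atoms: none
Why: Fluoride cleaves the silyl ether and fragments the silylethyl ester while the ketone is still masked, so no β-hydroxy ketone is exposed to fluoride.

Step 29
Reactants: 40 (2E,5R)-5-[(4S,5R)-3-{(2R,3E,5E,8R,9Z,11E)-10-ethyl-1-hydroxy-4,8-dimethyl-12-[(2R,3S)-3-methyl-6-oxo-3,6-dihydro-2H-pyran-2-yl]dodeca-3,5,9,11-tetraen-2-yl}-4-methyl-4,5-dihydro-1,2-oxazol-5-yl]-3-methylhex-2-enoic acid
Product: 42 (2E,5R,6R,7R,9S,10E,12E,15R,16Z,18E)-17-ethyl-6-hydroxy-9-(hydroxymethyl)-3,5,7,11,15-pentamethyl-19-[(2R,3S)-3-methyl-6-oxo-3,6-dihydro-2H-pyran-2-yl]-8-oxononadeca-2,10,12,16,18-pentaenoic acid, via hydroxy imine 41 (not isolated)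
Conditions: SmI2, THF, −40 to 0 °C; then B(OH)3, MeOH/H2O, 23 °C
Reagents that add atoms: water O
Why: Single-electron N–O cleavage of the isoxazoline followed by boric-acid-buffered hydrolysis of the β-hydroxy imine should release the β-hydroxy ketone under mildly acidic conditions that spare C9 and C7.

**Compound list**
1 | (E)-3-(tributylstannyl)prop-2-en-1-ol | CCCC[Sn](CCCC)(CCCC)/C=C/CO | starting material
2 | (E)-3-(tributylstannyl)prop-2-enal | CCCC[Sn](CCCC)(CCCC)/C=C/C=O | intermediate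
3 | (1E,3S,4S)-4-methyl-1-(tributylstannyl)hexa-1,5-dien-3-ol | CCCC[Sn](CCCC)(CCCC)/C=C/[C@@H](O)[C@@H](C)C=C | intermediate
4 | (1E,3S,4S)-4-methyl-1-(tributylstannyl)hexa-1,5-dien-3-yl prop-2-enoate | CCCC[Sn](CCCC)(CCCC)/C=C/[C@@H](OC(=O)C=C)[C@@H](C)C=C | intermediate
5 | (5S,6S)-5-methyl-6-[(E)-2-(tributylstannyl)ethenyl]-5,6-dihydro-2H-pyran-2-one | CCCC[Sn](CCCC)(CCCC)/C=C/[C@H]1OC(=O)C=C[C@@H]1C | intermediate
6 | (S)-4-benzyl-3-propanoyl-1,3-oxazolidin-2-one | CCC(=O)N1[C@@H](Cc2ccccc2)COC1=O | starting material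
7 | (S)-4-benzyl-3-[(R)-2-methylpent-4-ynoyl]-1,3-oxazolidin-2-one | C#CC[C@@H](C)C(=O)N1[C@@H](Cc2ccccc2)COC1=O | intermediate
8 | (R)-2-methylpent-4-yn-1-ol | C#CC[C@@H](C)CO | intermediate
9 | (2R,4E)-2-methyl-5-(4,4,5,5-tetramethyl-1,3,2-dioxaborolan-2-yl)pent-4-en-1-ol | OC[C@H](C)C/C=C/B1OC(C)(C)C(C)(C)O1 | intermediate
10 | pent-3-yn-1-ol | CC#CCCO | starting material
11 | O-zirconated (E)-alkenylzirconocene chloride from 10 | C/C(=C\CCO[Zr](Cl)(C1C=CC=C1)C1C=CC=C1)[Zr](Cl)(C1C=CC=C1)C1C=CC=C1 | intermediate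
12 | (E)-4-iodopent-3-en-1-ol | C/C(I)=C\CCO | intermediate
13 | (E)-4-iodopent-3-enoic acid | C/C(I)=C\CC(=O)O | intermediate
14 | (R)-4-benzyl-1,3-oxazolidin-2-one | O=C1N[C@H](Cc2ccccc2)CO1 | starting material
15 | (E)-4-iodopent-3-enoic pivalic anhydride | C/C(I)=C\CC(=O)OC(=O)C(C)(C)C | intermediate
16 | (R)-4-benzyl-3-[(E)-4-iodopent-3-enoyl]-1,3-oxazolidin-2-one | C/C(I)=C\CC(=O)N1[C@H](Cc2ccccc2)COC1=O | intermediate
17 | (R)-4-benzyl-3-[(2S,3E)-2-(hydroxymethyl)-4-iodopent-3-enoyl]-1,3-oxazolidin-2-one | C/C(I)=C\[C@@H](CO)C(=O)N1[C@H](Cc2ccccc2)COC1=O | intermediate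
18 | (2S,3E)-2-(hydroxymethyl)-4-iodo-N-methoxy-N-methylpent-3-enamide | C/C(I)=C\[C@@H](CO)C(=O)N(C)OC | intermediate
19 | (2S,3E)-2-{[(tert-butyldimethylsilyl)oxy]methyl}-4-iodo-N-methoxy-N-methylpent-3-enamide | C/C(I)=C\[C@@H](CO[Si](C)(C)C(C)(C)C)C(=O)N(C)OC | intermediate
20 | (2S,3E,5E,8R)-2-{[(tert-butyldimethylsilyl)oxy]methyl}-9-hydroxy-N-methoxy-N,4,8-trimethylnona-3,5-dienamide | OC[C@H](C)C/C=C/C(C)=C/[C@@H](CO[Si](C)(C)C(C)(C)C)C(=O)N(C)OC | intermediate
21 | (2S,3E,5E,8R)-2-{[(tert-butyldimethylsilyl)oxy]methyl}-N-methoxy-N,4,8-trimethyl-9-oxonona-3,5-dienamide | O=C[C@H](C)C/C=C/C(C)=C/[C@@H](CO[Si](C)(C)C(C)(C)C)C(=O)N(C)OC | intermediate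
22 | (2S,3E,5E,8R,9Z)-2-{[(tert-butyldimethylsilyl)oxy]methyl}-10-iodo-N-methoxy-N,4,8-trimethyldodeca-3,5,9-trienamide | CC/C(I)=C/[C@H](C)C/C=C/C(C)=C/[C@@H](CO[Si](C)(C)C(C)(C)C)C(=O)N(C)OC | intermediate
23 | (2S,3E,5E,8R,9Z)-2-{[(tert-butyldimethylsilyl)oxy]methyl}-10-iodo-4,8-dimethyldodeca-3,5,9-trienal | CC/C(I)=C/[C@H](C)C/C=C/C(C)=C/[C@@H](CO[Si](C)(C)C(C)(C)C)C=O | intermediate
24 | (2R,3E,5E,8R,9Z)-2-{[(tert-butyldimethylsilyl)oxy]methyl}-10-iodo-4,8-dimethyldodeca-3,5,9-trienal oxime | CC/C(I)=C/[C@H](C)C/C=C/C(C)=C/[C@@H](CO[Si](C)(C)C(C)(C)C)C=NO | intermediate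
25 | (2R,3E,5E,8R,9Z,11E)-2-{[(tert-butyldimethylsilyl)oxy]methyl}-10-ethyl-4,8-dimethyl-12-[(2R,3S)-3-methyl-6-oxo-3,6-dihydro-2H-pyran-2-yl]dodeca-3,5,9,11-tetraenal oxime | CCC(=C/[C@H](C)C/C=C/C(C)=C/[C@@H](CO[Si](C)(C)C(C)(C)C)C=NO)/C=C/[C@H]1OC(=O)C=C[C@@H]1C | intermediate
26 | methyl (R)-3-hydroxy-2-methylpropanoate | COC(=O)[C@H](C)CO | starting material
27 | methyl (R)-3-[(tert-butyldimethylsilyl)oxy]-2-methylpropanoate | COC(=O)[C@H](C)CO[Si](C)(C)C(C)(C)C | intermediate
28 | (R)-3-[(tert-butyldimethylsilyl)oxy]-2-methylpropanal | O=C[C@H](C)CO[Si](C)(C)C(C)(C)C | intermediate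
29 | tert-butyldimethyl{[(2S,3E)-2-methylpent-3-en-1-yl]oxy}silane | C/C=C/[C@H](C)CO[Si](C)(C)C(C)(C)C | intermediate
30 | (2S,3E)-2-methylpent-3-en-1-ol | C/C=C/[C@H](C)CO | intermediate
31 | 2-(trimethylsilyl)ethanol | C[Si](C)(C)CCO | starting material
32 | 2-(trimethylsilyl)ethyl 3-oxobutanoate | CC(=O)CC(=O)OCC[Si](C)(C)C | intermediate
33 | 2-(trimethylsilyl)ethyl (E)-3-{[(trifluoromethyl)sulfonyl]oxy}but-2-enoate | C/C(OS(=O)(=O)C(F)(F)F)=C\C(=O)OCC[Si](C)(C)C | intermediate
34 | hydroximoyl chloride of 25 | CCC(=C/[C@H](C)C/C=C/C(C)=C/[C@@H](CO[Si](C)(C)C(C)(C)C)C(Cl)=NO)/C=C/[C@H]1OC(=O)C=C[C@@H]1C | intermediate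
35 | nitrile oxide of the C8–C24 half | CCC(=C/[C@H](C)C/C=C/C(C)=C/[C@@H](CO[Si](C)(C)C(C)(C)C)C#[N+][O-])/C=C/[C@H]1OC(=O)C=C[C@@H]1C | intermediate
36 | isoxazoline alcohol, (4S,5S)-5-[(2R)-1-hydroxypropan-2-yl]-4-methyl-3-(C9–C24 chain of 25)-4,5-dihydro-1,2-oxazole | CCC(=C/[C@H](C)C/C=C/C(C)=C/[C@@H](CO[Si](C)(C)C(C)(C)C)C2=NO[C@H]([C@H](C)CO)[C@H]2C)/C=C/[C@H]1OC(=O)C=C[C@@H]1C | intermediate
37 | isoxazoline iodide, (4S,5S)-5-[(2S)-1-iodopropan-2-yl] analogue of 36 | CCC(=C/[C@H](C)C/C=C/C(C)=C/[C@@H](CO[Si](C)(C)C(C)(C)C)C2=NO[C@H]([C@H](C)CI)[C@H]2C)/C=C/[C@H]1OC(=O)C=C[C@@H]1C | intermediate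
38 | alkylzinc iodide from 37 | CCC(=C/[C@H](C)C/C=C/C(C)=C/[C@@H](CO[Si](C)(C)C(C)(C)C)C2=NO[C@H]([C@H](C)C[Zn]I)[C@H]2C)/C=C/[C@H]1OC(=O)C=C[C@@H]1C | intermediate
39 | 2-(trimethylsilyl)ethyl (2E,5R)-3-methyl-5-[(4S,5R)-4-methyl-3-(C9–C24 chain of 25)-4,5-dihydro-1,2-oxazol-5-yl]hex-2-enoate | CCC(=C/[C@H](C)C/C=C/C(C)=C/[C@@H](CO[Si](C)(C)C(C)(C)C)C2=NO[C@H]([C@H](C)C/C(C)=C/C(=O)OCC[Si](C)(C)C)[C@H]2C)/C=C/[C@H]1OC(=O)C=C[C@@H]1C | intermediate
40 | isoxazoline diol acid (name as in step 28) | CCC(=C/[C@H](C)C/C=C/C(C)=C/[C@@H](CO)C2=NO[C@H]([C@H](C)C/C(C)=C/C(=O)O)[C@H]2C)/C=C/[C@H]1OC(=O)C=C[C@@H]1C | intermediate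
41 | C8 imine of the target (β-hydroxy imine) | CCC(=C/[C@H](C)C/C=C/C(C)=C/[C@@H](CO)C(=N)[C@H](C)[C@H](O)[C@H](C)C/C(C)=C/C(=O)O)/C=C/[C@H]1OC(=O)C=C[C@@H]1C | intermediate
42 | (2E,5R,6R,7R,9S,10E,12E,15R,16Z,18E)-17-ethyl-6-hydroxy-9-(hydroxymethyl)-3,5,7,11,15-pentamethyl-19-[(2R,3S)-3-methyl-6-oxo-3,6-dihydro-2H-pyran-2-yl]-8-oxononadeca-2,10,12,16,18-pentaenoic acid | CCC(=C/[C@H](C)C/C=C/C(C)=C/[C@@H](CO)C(=O)[C@H](C)[C@H](O)[C@H](C)C/C(C)=C/C(=O)O)/C=C/[C@H]1OC(=O)C=C[C@@H]1C | target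

**Step count and risks**
Total steps: 29. Longest linear sequence: 16 steps (8–13, 14–18, 25–29).

Step 25 (key step). The chelate control may be incomplete, so that the wrong face or the wrong regiochemistry is attacked. The hypochlorite may also chlorinate the dienes, the nitrile oxide may add to the dienes of a second molecule, or the alkoxides may open the lactone. Fallback: the southern half is completed first and the cycloaddition is run without magnesium. It sets out from 30 and 33: 30 is converted (I2, PPh3, imidazole) into (2E,4S)-5-iodo-4-methylpent-2-ene F1. Zinc insertion gives the alkylzinc iodide F2, and Negishi coupling with 33 gives 2-(trimethylsilyl)ethyl (2E,5R,6E)-3,5-dimethylocta-2,6-dienoate F3. Nitrile oxide 35, generated from 25 through 34 by slow addition of Et3N, is then added thermally to the C6=C7 bond of F3 (used in excess). Facial control is then only that of the C5 stereocentre and diastereomers must be separated. The route comes back at 39.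

Step 16. The basic iodo-ylide may give low conversion, E isomer and epoxide by-products, and may epimerize the α-methyl aldehyde. Fallback: from 21, dibromo-olefination (CBr4, PPh3, CH2Cl2, 0 °C) gives the 10,10-dibromo-9-ene F4. Trans-selective Negishi mono-ethylation (EtZnCl, PdCl2(DPEphos), THF, 0 °C) replaces the bromine trans to the chain and gives the (Z)-10-bromo analogue of 22, F5. Reduction with i-Bu2AlH gives the bromo aldehyde F6, and NH2OH·HCl/pyridine gives the bromo oxime F7. Stille coupling of F7 with 5 comes back at 25.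

Step 29. Divalent samarium may over-reduce the conjugated lactone or the enoic acid in the presence of the free acid, and C9 may epimerize or lose its hydroxymethyl arm during imine hydrolysis. Fallback: the ketone is unmasked before deprotection and by a different mechanism. From 39, Mo(CO)6 in MeCN/H2O at 70 °C cleaves the N–O bond to the silylated imine F8, which hydrolyses in the same flask to the fully protected β-hydroxy ketone F9. TASF buffered with AcOH in DMF at 0 °C then removes both silicon groups and the route comes back at 42.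

**Further compounds**
F1 | step 25 | (2E,4S)-5-iodo-4-methylpent-2-ene | C/C=C/[C@H](C)CI
F2 | step 25 | [(2S,3E)-2-methylpent-3-en-1-yl]zinc iodide | C/C=C/[C@H](C)C[Zn]I
F3 | step 25 | 2-(trimethylsilyl)ethyl (2E,5R,6E)-3,5-dimethylocta-2,6-dienoate | C/C=C/[C@H](C)C/C(C)=C/C(=O)OCC[Si](C)(C)C
F4 | step 16 | (2S,3E,5E,8R)-10,10-dibromo-2-{[(tert-butyldimethylsilyl)oxy]methyl}-N-methoxy-N,4,8-trimethyldeca-3,5,9-trienamide | BrC(Br)=C[C@H](C)C/C=C/C(C)=C/[C@@H](CO[Si](C)(C)C(C)(C)C)C(=O)N(C)OC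
F5 | step 16 | (2S,3E,5E,8R,9Z)-10-bromo-2-{[(tert-butyldimethylsilyl)oxy]methyl}-N-methoxy-N,4,8-trimethyldodeca-3,5,9-trienamide | CC/C(Br)=C/[C@H](C)C/C=C/C(C)=C/[C@@H](CO[Si](C)(C)C(C)(C)C)C(=O)N(C)OC
F6 | step 16 | (2S,3E,5E,8R,9Z)-10-bromo-2-{[(tert-butyldimethylsilyl)oxy]methyl}-4,8-dimethyldodeca-3,5,9-trienal | CC/C(Br)=C/[C@H](C)C/C=C/C(C)=C/[C@@H](CO[Si](C)(C)C(C)(C)C)C=O
F7 | step 16 | (2R,3E,5E,8R,9Z)-10-bromo-2-{[(tert-butyldimethylsilyl)oxy]methyl}-4,8-dimethyldodeca-3,5,9-trienal oxime | CC/C(Br)=C/[C@H](C)C/C=C/C(C)=C/[C@@H](CO[Si](C)(C)C(C)(C)C)C=NO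
F8 | step 29 | C8 imine of the silyl ether and silylethyl ester of the target | CCC(=C/[C@H](C)C/C=C/C(C)=C/[C@@H](CO[Si](C)(C)C(C)(C)C)C(=N)[C@H](C)[C@H](O)[C@H](C)C/C(C)=C/C(=O)OCC[Si](C)(C)C)/C=C/[C@H]1OC(=O)C=C[C@@H]1C
F9 | step 29 | silyl ether and silylethyl ester of the target | CCC(=C/[C@H](C)C/C=C/C(C)=C/[C@@H](CO[Si](C)(C)C(C)(C)C)C(=O)[C@H](C)[C@H](O)[C@H](C)C/C(C)=C/C(=O)OCC[Si](C)(C)C)/C=C/[C@H]1OC(=O)C=C[C@@H]1C
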